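**Plan**
Ring numbering: C1 carries CH2SO2Me, C2 Br, C3 and C4 OH, C5 and C6 Br.
Retrosynthesis: C2–Br and C5–Br go back to C–H and C6–Br to C6–CO2tBu; the ring is then cut at C1–C2 and C5–C6.
Enabling feature: in the benzene ring the adjacent oxygen-bearing carbons C3/C4 with their neighbours C2/C5 are a latent 2,3-dioxygenated butadiene, and C1/C6 are the two carbons of an alkyne bearing CH2SO2Me and an ester that stands in for the C6 bromine.
Forward: the sulfone ynoate is made in three steps from propargyl bromide; one Diels–Alder reaction with the bis(silyloxy)diene closes the only ring; DDQ then TFA give the catechol acid; bromine sets all three C–Br bonds, the one at C6 by ipso-bromodecarboxylation.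
Stereochemistry: none has to be set, because the target is an achiral, fully substituted arene.

Key step: step 4

Remark: the target has no stereocentre, so the request for a single enantiomer is met by the constitution alone; the ester is carried as the tert-butyl ester so that it can be removed by acid, because base would expose the catechol to air oxidation and the p-hydroxybenzyl sulfone to sulfinate loss.

Step 1
Reactants: 1 propargyl bromide (3-bromoprop-1-yne); 2 sodium methanethiolate
Product: 3 3-(methylsulfanyl)prop-1-yne (methyl propargyl sulfide)
Conditions: NaSMe (1.0 equiv), 1 (1.05 equiv), MeOH, 0 °C → rt; pentane extraction, careful distillation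
Reagents that add atoms: none
Why: SN2 thioether formation at a primary propargylic bromide is fast at 0 °C, and keeping the thiolate as the limiting reagent at low temperature should avoid base-induced isomerisation to the allenyl sulfide.

Step 2
Reactants: 3 3-(methylsulfanyl)prop-1-yne; 4 di-tert-butyl dicarbonate
Product: 6 tert-butyl 4-(methylsulfanyl)but-2-ynoate, via lithium 3-(methylsulfanyl)prop-1-yn-1-ide 5 (not isolated)
Conditions: n-BuLi (1.05 equiv), THF, −78 °C; cannulated into Boc2O (1.2 equiv), THF, −78 °C; sat. aq NH4Cl at −78 °C
Reagents that add atoms: none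
Why: the terminal alkyne C–H is the most acidic site, and C-acylation of the lithium acetylide with Boc2O is a standard way to tert-butyl alkynoates, inverse addition and a cold quench keeping the acidic γ-CH2 of the product away from excess base.

Step 3
Reactants: 6 tert-butyl 4-(methylsulfanyl)but-2-ynoate
Product: 8 tert-butyl 4-(methylsulfonyl)but-2-ynoate, via tert-butyl 4-(methylsulfinyl)but-2-ynoate 7 (not isolated)
Conditions: Oxone (1.5 equiv of the triple salt), MeOH/H2O 1:1, 0 °C → rt; EtOAc extraction without basic wash
Reagents that add atoms: potassium peroxymonosulfate (active component of Oxone), [K+].[O-]S(=O)(=O)OO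
Why: electrophilic S-oxidation of a sulfide through the sulfoxide to the sulfone with Oxone leaves the electron-poor alkyne untouched, and the acidic medium should prevent propargyl-to-allenyl isomerisation of the product.

Step 4
Reactants: 8 tert-butyl 4-(methylsulfonyl)but-2-ynoate; 9 2,3-bis(trimethylsilyloxy)buta-1,3-diene
Product: 10 tert-butyl 2-[(methylsulfonyl)methyl]-4,5-bis(trimethylsilyloxy)cyclohexa-1,4-diene-1-carboxylate
Conditions: 9 (2.5 equiv), toluene (2 M), BHT (cat.), silanised sealed tube, Ar, 110 °C; excess diene removed under vacuum, crude adduct used directly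
Reagents that add atoms: none
Why: A concerted, suprafacial [4+2] cycloaddition of normal electron demand pairs the high-lying HOMO of the bis(silyl enol ether) diene with the LUMO of the alkynoate, which the ester lowers by conjugation and the CH2SO2Me group lowers further by induction. The closest known reaction type is the thermal Diels–Alder reaction of 2,3-bis(silyloxy)butadienes with acetylenic esters, whose 1,4-cyclohexadiene adducts are oxidised to catechols. The single six-membered carbocycle is closed by intermolecular [4+2] cycloaddition, the two new σ-bonds (C1–C2 and C5–C6 of the target) forming in the same event. No stereocentre arises, since the diene termini become ring CH2 groups and the alkyne carbons stay sp2. The selectivity needed is chemoselectivity for cycloaddition over isomerisation of the propargylic sulfone to the allenyl sulfone and over desilylation of the diene; it is secured by the absence of any base or protic additive, by silanised glassware and by an excess of diene, while the symmetric diene removes any regiochemical question.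

Step 5
Reactants: 10 tert-butyl 2-[(methylsulfonyl)methyl]-4,5-bis(trimethylsilyloxy)cyclohexa-1,4-diene-1-carboxylate
Product: 13 4,5-dihydroxy-2-[(methylsulfonyl)methyl]benzoic acid, via tert-butyl 2-[(methylsulfonyl)methyl]-4,5-bis(trimethylsilyloxy)benzoate 11 (not isolated), via tert-butyl 4,5-dihydroxy-2-[(methylsulfonyl)methyl]benzoate 12 (not isolated)
Conditions: DDQ (1.0 equiv), toluene, 0 °C → rt, filtration; then TFA/CH2Cl2/H2O (10:10:1), rt
Reagents that add atoms: none
Why: quinone dehydrogenation of a 1,4-cyclohexadiene (hydride abstraction from the doubly allylic CH2, then proton loss) should give the arene, after which acidolysis removes the aryl silyl ethers at once and the tert-butyl ester more slowly, with water trapping the tert-butyl cation and no base ever touching the catechol.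

Step 6
Reactants: 13 4,5-dihydroxy-2-[(methylsulfonyl)methyl]benzoic acid
Product: 15 3,4,6-tribromo-5-[(methylsulfonyl)methyl]benzene-1,2-diol, via 3,6-dibromo-4,5-dihydroxy-2-[(methylsulfonyl)methyl]benzoic acid 14 (not isolated)
Conditions: Br2 (3.3 equiv), AcOH/H2O 4:1, rt → 50 °C; aq. NaHSO3 quench
Reagents that add atoms: bromine, BrBr
Why: electrophilic aromatic bromination should first fill the two positions ortho to the hydroxyls, and ipso attack of bromine at the carboxyl-bearing carbon para to the C3 hydroxyl with loss of CO2 (bromodecarboxylation of a 4-hydroxybenzoic acid) then sets the third bromine, the reductive quench returning any o-quinone to the catechol.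

**Compound list**
1 | propargyl bromide (3-bromoprop-1-yne) | C#CCBr | starting material
2 | sodium methanethiolate | C[S-].[Na+] | starting material
3 | 3-(methylsulfanyl)prop-1-yne | C#CCSC | intermediate
4 | di-tert-butyl dicarbonate | CC(C)(C)OC(=O)OC(=O)OC(C)(C)C | starting material
5 | lithium 3-(methylsulfanyl)prop-1-yn-1-ide (formed in the flask, not isolated) | [Li]C#CCSC | intermediate
6 | tert-butyl 4-(methylsulfanyl)but-2-ynoate | CSCC#CC(=O)OC(C)(C)C | intermediate
7 | tert-butyl 4-(methylsulfinyl)but-2-ynoate (racemic at sulfur, not isolated) | CS(=O)CC#CC(=O)OC(C)(C)C | intermediate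
8 | tert-butyl 4-(methylsulfonyl)but-2-ynoate | CS(=O)(=O)CC#CC(=O)OC(C)(C)C | intermediate
9 | 2,3-bis(trimethylsilyloxy)buta-1,3-diene | C=C(O[Si](C)(C)C)C(=C)O[Si](C)(C)C | starting material
10 | tert-butyl 2-[(methylsulfonyl)methyl]-4,5-bis(trimethylsilyloxy)cyclohexa-1,4-diene-1-carboxylate | CC(C)(C)OC(=O)C1=C(CS(C)(=O)=O)CC(O[Si](C)(C)C)=C(O[Si](C)(C)C)C1 | intermediate
11 | tert-butyl 2-[(methylsulfonyl)methyl]-4,5-bis(trimethylsilyloxy)benzoate (not isolated) | CC(C)(C)OC(=O)c1cc(O[Si](C)(C)C)c(O[Si](C)(C)C)cc1CS(C)(=O)=O | intermediate
12 | tert-butyl 4,5-dihydroxy-2-[(methylsulfonyl)methyl]benzoate (not isolated) | CC(C)(C)OC(=O)c1cc(O)c(O)cc1CS(C)(=O)=O | intermediate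
13 | 4,5-dihydroxy-2-[(methylsulfonyl)methyl]benzoic acid | OC(=O)c1cc(O)c(O)cc1CS(C)(=O)=O | intermediate
14 | 3,6-dibromo-4,5-dihydroxy-2-[(methylsulfonyl)methyl]benzoic acid (not isolated) | OC(=O)c1c(Br)c(O)c(O)c(Br)c1CS(C)(=O)=O | intermediate
15 | 3,4,6-tribromo-5-[(methylsulfonyl)methyl]benzene-1,2-diol | CS(=O)(=O)Cc1c(Br)c(O)c(O)c(Br)c1Br | target

**Count**
Total steps: 6. Longest linear sequence: 6 steps (1 → 3 → 6 → 8 → 10 → 13 → 15); diene 9 is purchased.

**Steps most likely to fail**

Step 4. The propargylic sulfone may isomerise to the allenyl sulfone on hot glass or with adventitious base, so that the allene and not the alkyne is consumed. The cycloaddition may also be so slow that the silyl diene hydrolyses and oligomerises first. The fallback runs the cycloaddition at the sulfide oxidation level with a diene that tolerates forcing conditions. Setting out from 6, heating with commercial 2,3-dimethoxybuta-1,3-diene (xylene, 150 °C, sealed tube) should give tert-butyl 4,5-dimethoxy-2-[(methylsulfanyl)methyl]cyclohexa-1,4-diene-1-carboxylate F1, which has no acidic sulfonyl CH2 to isomerise. DDQ in toluene should aromatise it to tert-butyl 4,5-dimethoxy-2-[(methylsulfanyl)methyl]benzoate F2. Oxidation with mCPBA (2.2 equiv, CH2Cl2, 0 °C) then gives tert-butyl 4,5-dimethoxy-2-[(methylsulfonyl)methyl]benzoate F3. BBr3 (CH2Cl2, −78 °C → rt) cleaves both methyl ethers and the tert-butyl ester, and the route is rejoined at 13.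

Step 6. Ipso attack at the carboxyl-bearing carbon may stall once that carbon is buttressed by an ortho bromine and the CH2SO2Me group and the ring is deactivated, leaving the reaction at the dibromo acid stage. Prolonged exposure to excess bromine may then degrade the catechol oxidatively. The fallback removes the carboxyl group before any bromine is introduced. Setting out from 13, copper-catalysed protodecarboxylation (Cu2O, 1,10-phenanthroline, NMP, 170 °C, Ar; the acid substrate keeps the medium non-basic) should give 4-[(methylsulfonyl)methyl]benzene-1,2-diol F4. Its three free ring positions are each ortho or para to a hydroxyl, so Br2 (3.1 equiv, AcOH, rt), the classical exhaustive bromination of a 4-alkylcatechol, should lead directly to 15.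

Step 5. DDQ may add to the electron-rich enediol bis(silyl ether) instead of abstracting hydride, or may over-oxidise the arene to an o-quinone once silyl groups are lost. The fallback reaches the aromatic oxidation level through the enediol instead of by dehydrogenation. Setting out from 10, bromine (1.0 equiv, CH2Cl2, −78 °C) should convert the bis(silyloxy)alkene into the α-diketone tert-butyl 2-[(methylsulfonyl)methyl]-4,5-dioxocyclohex-1-ene-1-carboxylate F5, as in the known oxidation of acyloin bis(silyl ethers) to 1,2-diones. This diketone is the keto tautomer of a catechol and should enolise twice to 12, where the route is rejoined; 12 is then carried through the TFA stage of step 5.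

**Further compounds**
F1 | step 4 | tert-butyl 4,5-dimethoxy-2-[(methylsulfanyl)methyl]cyclohexa-1,4-diene-1-carboxylate | CC(C)(C)OC(=O)C1=C(CSC)CC(OC)=C(OC)C1
F2 | step 4 | tert-butyl 4,5-dimethoxy-2-[(methylsulfanyl)methyl]benzoate | CC(C)(C)OC(=O)c1cc(OC)c(OC)cc1CSC
F3 | step 4 | tert-butyl 4,5-dimethoxy-2-[(methylsulfonyl)methyl]benzoate | CC(C)(C)OC(=O)c1cc(OC)c(OC)cc1CS(C)(=O)=O
F4 | step 6 | 4-[(methylsulfonyl)methyl]benzene-1,2-diol | CS(=O)(=O)Cc1ccc(O)c(O)c1
F5 | step 5 | tert-butyl 2-[(methylsulfonyl)methyl]-4,5-dioxocyclohex-1-ene-1-carboxylate | CC(C)(C)OC(=O)C1=C(CS(C)(=O)=O)CC(=O)C(=O)C1
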